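**Retrosynthetic overview**

1. The butenolide is attached last and intact, by B-alkyl Suzuki coupling at C12 of a C9-vinyl decalin; C17 comes from reduction of an equatorial C8 ester and the C19 acid from a benzyl ester.
2. The saturated decalin comes from a ring-B dienoate (C5=C6–C7=C8–CO2Me): hydrogenation sets the trans ring fusion at C5 and base equilibration sets C8.
3. Key disconnection: C5–C10 and C8–C9 together, by intramolecular Diels–Alder reaction of a 2-pyrone-3-carboxylate with an (E)-alkene followed by loss of CO2. Rings A and B form in this one step from a flat, monocyclic precursor with a single stereocentre (C4).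
4. Enabling feature: ring B carries a carboxyl-level carbon (C17) on C8, and its C5 sits on the quaternary C4. C5–C6–C7–C8(C17) is therefore the C6–C5–C4–C3(CO2Me) edge of a pyrone anchored on C4, and C9–C10, with C11 cis to C20, is an (E)-trisubstituted alkene held three carbons (C1–C3, the future ring A) away.
5. The pyrone comes from a methyl ketone (acetoacetate C4 centre, auxiliary-controlled methylation); the alkene chain comes from alkyne carboalumination.

Key step: step 8

Remark on names: locants C1–C20 are the labdane locants of the target (C4 carries C18 methyl and C19 carboxyl, C10 carries C20, C8 carries C17, C9 carries C11–C12). α is the face opposite to C20, β the face of C20.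

Assumption: in step 6 the sense of induction of the valine-derived lithio-enamine depends on the external ligand (HMPA or THF). The ligand, or failing that the L-valine ester, is chosen so that methylation gives the (S)-keto ester.

**Step 1**
Reactants: 1 tert-butyldimethyl(pent-4-yn-1-yloxy)silane; 2 oxirane
Product: 5 (3E)-7-{[tert-butyl(dimethyl)silyl]oxy}-4-methylhept-3-en-1-ol, via alkenyldimethylalane 3 (not isolated), via lithium alkenylalanate 4 (not isolated)
Conditions: AlMe3, Cp2ZrCl2 (cat.), CH2Cl2, 0 °C → rt; solvent exchange to hexane/THF, n-BuLi, −78 °C; 2, −78 °C → rt; cold dilute aq. HCl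
Reagents that add atoms: trimethylaluminium, C[Al](C)C
Why: Zirconium-catalysed carboalumination (Negishi) adds methyl and aluminium syn across the terminal alkyne with methyl on the internal carbon, and the derived alanate opens oxirane with retention, so the (E)-trisubstituted alkene (C20 cis to C11) is fixed here.

**Step 2**
Reactants: 5 (3E)-7-{[tert-butyl(dimethyl)silyl]oxy}-4-methylhept-3-en-1-ol
Product: 6 tert-butyl{[(4E)-7-chloro-4-methylhept-4-en-1-yl]oxy}dimethylsilane
Conditions: PPh3, NCS, THF, 0 °C → rt
Reagents that add atoms: N-chlorosuccinimide, O=C1CCC(=O)N1Cl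
Why: Appel-type chlorination converts the primary alcohol by SN2 under neutral conditions that the silyl ether and the alkene tolerate; the chloride is the latent C11=C12 vinyl group.

**Step 3**
Reactants: 6 tert-butyl{[(4E)-7-chloro-4-methylhept-4-en-1-yl]oxy}dimethylsilane
Product: 7 (3E)-7-bromo-1-chloro-4-methylhept-3-ene
Conditions: Ph3PBr2, CH2Cl2, 0 °C → rt
Reagents that add atoms: dibromotriphenylphosphorane, BrP(Br)(c1ccccc1)(c1ccccc1)c1ccccc1
Why: Ph3PBr2 cleaves a primary silyl ether and brominates it in one operation (Appel-type, via the alkoxyphosphonium salt), giving a bromide far more reactive in SN2 than the chloride at the other end.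

**Step 4**
Reactants: 7 (3E)-7-bromo-1-chloro-4-methylhept-3-ene; 8 benzyl 3-oxobutanoate
Product: 9 benzyl (6E)-2-acetyl-9-chloro-6-methylnon-6-enoate (racemic)
Conditions: NaH, THF/DMF, 0 → 50 °C
Reagents that add atoms: none
Why: Acetoacetic ester alkylation: the sodium enolate displaces the primary bromide chemoselectively, the chloride being too slow to compete; the new C4 centre is racemic and is erased in the next step.

**Step 5**
Reactants: 9 benzyl (6E)-2-acetyl-9-chloro-6-methylnon-6-enoate; 10 tert-butyl D-valinate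
Product: 11 benzyl (2Z,6E)-2-[1-({(2R)-1-tert-butoxy-3-methyl-1-oxobutan-2-yl}amino)ethylidene]-9-chloro-6-methylnon-6-enoate
Conditions: BF3·OEt2 (cat.), benzene, reflux, Dean–Stark
Reagents that add atoms: none
Why: Acid-catalysed condensation of a β-keto ester with the amino ester gives the hydrogen-bonded (Z)-enamino ester, which removes the C4 stereocentre and installs the chiral controller.

**Step 6**
Reactants: 11 benzyl (2Z,6E)-2-[1-({(2R)-1-tert-butoxy-3-methyl-1-oxobutan-2-yl}amino)ethylidene]-9-chloro-6-methylnon-6-enoate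
Product: 13 benzyl (2S,6E)-2-acetyl-9-chloro-2,6-dimethylnon-6-enoate, via C-methylated ketimine 12 (not isolated)
Conditions: LDA, PhMe, −78 °C; HMPA; MeI, −78 → −40 °C; aq. citric acid, THF, rt
Reagents that add atoms: iodomethane, CI; water, O
Why: Auxiliary-controlled alkylation of a chiral lithio-enamine (aza-enolate): lithium is chelated by the enamino ester and the valine ester carbonyl, HMPA bound to lithium opposite the isopropyl group is thought to shield one face, methyl iodide enters from the other (Re) and sets the quaternary C4 centre, and mild acid hydrolysis returns the ketone and the auxiliary.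

**Step 7**
Reactants: 13 benzyl (2S,6E)-2-acetyl-9-chloro-2,6-dimethylnon-6-enoate; 14 dimethyl 2-(methoxymethylidene)propanedioate
Product: 16 methyl 6-[(2S,6E)-1-(benzyloxy)-9-chloro-2,6-dimethyl-1-oxonon-6-en-2-yl]-2-oxo-2H-pyran-3-carboxylate, via enone malonate 15 (not isolated)
Conditions: LDA, THF, −78 °C; 14, −78 °C → rt; 1 M HCl
Reagents that add atoms: none
Why: Pyrone annulation of a methyl ketone: the kinetic enolate (the only enolizable site) undergoes addition–elimination with the methoxymethylene malonate and the resulting enol lactonizes onto one ester with loss of methanol; the quaternary C4 centre cannot epimerize.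

**Step 8**
Reactants: 16 methyl 6-[(2S,6E)-1-(benzyloxy)-9-chloro-2,6-dimethyl-1-oxonon-6-en-2-yl]-2-oxo-2H-pyran-3-carboxylate
Product: 18 19-benzyl 17-methyl 12-chloro-13,14,15,16-tetranorlabda-5,7-diene-17,19-dioate (4β-CO2Bn, 4α-Me, 10β-Me, 9α-H), via bridged lactone 17 (not isolated)
Conditions: PhMe (0.01 M), BHT (cat.), sealed tube, 150 → 170 °C
Reagents that add atoms: none
Why: The electron-poor 2-pyrone-3-carboxylate (4π: pyrone C6–C5–C4–C3 = C5–C6–C7–C8) adds across the tethered, unactivated (E)-trisubstituted alkene C10=C9 in a thermal intramolecular inverse-demand Diels–Alder reaction, and the bridged lactone 17 then loses CO2 by retro-[4+2] to the dienoate, so the flat pyrone ring becomes ring B; the closest known reaction type is the Diels–Alder/CO2-extrusion chemistry of 3-carboalkoxy-2-pyrones with unactivated and tethered alkenes. Ring A closes through the C5–C10 bond over the three-carbon tether C1–C3 (six-membered, chair-like; the tether length allows only this regiochemistry), and ring B is assembled from the four pyrone carbons plus C9 and C10 through the C8–C9 bond, the lactone bridge being a temporary ring that leaves as CO2. C9 and C10 are set relative to each other by suprafacial addition to the E-alkene (C20 cis to C11), and the orientation of the lactone bridge is of no consequence because both bridge epimers collapse to the same diene. Their absolute configuration is relayed from C4: the needed transition state holds the C19 ester gauche to the forming C5–C10 bond (syn to C20) and the C4 methyl group anti, an arrangement favoured by the smaller 1,3-diaxial demand of a flat ester toward C20 but opposed by a Felkin–Anh-type preference for ester-anti, so only a moderate bias is expected and the unwanted diastereomer (not an enantiomer) is removed by chromatography. C5 and C8 are left sp2 on purpose, as a dienoate that steps 9 and 10 convert into the trans ring fusion and the equatorial C17 group.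

**Step 9**
Reactants: 18 19-benzyl 17-methyl 12-chloro-13,14,15,16-tetranorlabda-5,7-diene-17,19-dioate
Product: 19 12-chloro-17-methoxy-17-oxo-13,14,15,16-tetranorlabdan-19-oic acid, 8β-ester epimer (5α-H, 8α-H, 9α-H)
Conditions: H2 (3 atm), 10% Pd/C, EtOAc, rt
Reagents that add atoms: none
Why: Heterogeneous hydrogenation delivers hydrogen to the dienoate from the α-face, away from the C10 methyl group and the axial C19 ester, so C5 becomes 5α-H (trans ring fusion) while the benzyl ester is hydrogenolysed; C8 is expected mainly as the axial ester and is corrected in step 10, and a primary alkyl chloride survives these conditions.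

**Step 10**
Reactants: 19 12-chloro-17-methoxy-17-oxo-13,14,15,16-tetranorlabdan-19-oic acid, 8β-ester epimer
Product: 20 12-chloro-17-methoxy-17-oxo-13,14,15,16-tetranorlabdan-19-oic acid, 8α-ester epimer (5α-H, 8β-H, 9α-H)
Conditions: NaOMe, MeOH, 50 °C; aq. HCl
Reagents that add atoms: none
Why: Thermodynamic epimerization through the ester enolate moves the C8 ester from the axial site (1,3-diaxial to C20) to the equatorial α-site trans to the C9 side chain.

**Step 11**
Reactants: 20 12-chloro-17-methoxy-17-oxo-13,14,15,16-tetranorlabdan-19-oic acid, 8α-ester epimer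
Product: 23 17-methoxy-17-oxo-13,14,15,16-tetranorlabd-11-en-19-oic acid (5α-H, 8β-H, 9α-H), via C12 aryl selenide 21 (not isolated), via C12 aryl selenoxide 22 (not isolated)
Conditions: (2-O2NC6H4Se)2, NaBH4, EtOH/DMF, 0 °C → rt; 20 (Na salt), 60 °C; then 30% H2O2, THF, 0 °C → rt
Reagents that add atoms: none
Why: Selenoxide syn-elimination (Grieco-type): the arylselenolate displaces the primary chloride by SN2, oxidation gives the selenoxide, and elimination can only occur toward C11, which unmasks the terminal vinyl group under non-basic conditions.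

**Step 12**
Reactants: 23 17-methoxy-17-oxo-13,14,15,16-tetranorlabd-11-en-19-oic acid
Product: 24 17-hydroxy-13,14,15,16-tetranorlabd-11-en-19-oic acid (5α-H, 8β-H, 9α-H)
Conditions: LiOtBu (1 equiv), THF, 0 °C; LiBH4, 0 °C → rt; aq. HCl
Reagents that add atoms: none
Why: Chemoselective borohydride reduction: LiBH4 reduces the secondary methyl ester to the C17 primary alcohol, while the alkene and the hindered tertiary carboxylate (pre-formed as its lithium salt so that no borane is generated) are untouched.

**Step 13**
Reactants: 24 17-hydroxy-13,14,15,16-tetranorlabd-11-en-19-oic acid; 25 3-bromofuran-2(5H)-one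
Product: 27 (4S,5R,8R,9S,10R)-17-hydroxylabd-13-en-16,15-olid-19-oic acid (CNP0562063.1), via C12 B-alkyl-9-BBN adduct 26 (not isolated)
Conditions: 9-BBN, THF, 0 °C → rt; then 25, PdCl2(dppf), AsPh3, K3PO4 (aq.), DMF, rt; aq. HCl
Reagents that add atoms: none
Why: Anti-Markovnikov hydroboration with 9-BBN places boron on C12 (hydroxyl and carboxyl are taken up as B–O derivatives by excess reagent), and B-alkyl Suzuki–Miyaura coupling with the α-bromobutenolide, a vinyl bromide of the α-halo enoate class, forms the C12–C13 bond and delivers the target after aqueous acidic work-up.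

**Compound list**

1 | tert-butyldimethyl(pent-4-yn-1-yloxy)silane | C#CCCCO[Si](C)(C)C(C)(C)C | starting material
2 | oxirane | C1CO1 | starting material
3 | [(1E)-5-{[tert-butyl(dimethyl)silyl]oxy}-2-methylpent-1-en-1-yl]dimethylalane | CC(C)(C)[Si](C)(C)OCCC/C(C)=C/[Al](C)C | intermediate
4 | lithium butyl[(1E)-5-{[tert-butyl(dimethyl)silyl]oxy}-2-methylpent-1-en-1-yl]dimethylalanate | [Li+].CCCC[Al-](C)(C)/C=C(\C)CCCO[Si](C)(C)C(C)(C)C | intermediate
5 | (3E)-7-{[tert-butyl(dimethyl)silyl]oxy}-4-methylhept-3-en-1-ol | OCC/C=C(\C)CCCO[Si](C)(C)C(C)(C)C | intermediate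
6 | tert-butyl{[(4E)-7-chloro-4-methylhept-4-en-1-yl]oxy}dimethylsilane | ClCC/C=C(\C)CCCO[Si](C)(C)C(C)(C)C | intermediate
7 | (3E)-7-bromo-1-chloro-4-methylhept-3-ene | ClCC/C=C(\C)CCCBr | intermediate
8 | benzyl 3-oxobutanoate | CC(=O)CC(=O)OCc1ccccc1 | starting material
9 | benzyl (6E)-2-acetyl-9-chloro-6-methylnon-6-enoate (racemic) | ClCC/C=C(\C)CCCC(C(C)=O)C(=O)OCc1ccccc1 | intermediate
10 | tert-butyl D-valinate | CC(C)[C@@H](N)C(=O)OC(C)(C)C | starting material
11 | benzyl (2Z,6E)-2-[1-({(2R)-1-tert-butoxy-3-methyl-1-oxobutan-2-yl}amino)ethylidene]-9-chloro-6-methylnon-6-enoate | C/C(N[C@H](C(C)C)C(=O)OC(C)(C)C)=C(\CCC/C(C)=C/CCCl)C(=O)OCc1ccccc1 | intermediate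
12 | benzyl (2S,6E)-2-{N-[(2R)-1-tert-butoxy-3-methyl-1-oxobutan-2-yl]ethanimidoyl}-9-chloro-2,6-dimethylnon-6-enoate | ClCC/C=C(\C)CCC[C@](C)(C(=O)OCc1ccccc1)C(C)=N[C@H](C(C)C)C(=O)OC(C)(C)C | intermediate
13 | benzyl (2S,6E)-2-acetyl-9-chloro-2,6-dimethylnon-6-enoate | ClCC/C=C(\C)CCC[C@](C)(C(=O)OCc1ccccc1)C(C)=O | intermediate
14 | dimethyl 2-(methoxymethylidene)propanedioate | COC=C(C(=O)OC)C(=O)OC | starting material
15 | dimethyl 2-[(1E,4S,8E)-4-[(benzyloxy)carbonyl]-11-chloro-4,8-dimethyl-3-oxoundeca-1,8-dien-1-yl]propanedioate | ClCC/C=C(\C)CCC[C@](C)(C(=O)OCc1ccccc1)C(=O)/C=C/C(C(=O)OC)C(=O)OC | intermediate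
16 | methyl 6-[(2S,6E)-1-(benzyloxy)-9-chloro-2,6-dimethyl-1-oxonon-6-en-2-yl]-2-oxo-2H-pyran-3-carboxylate | ClCC/C=C(\C)CCC[C@](C)(C(=O)OCc1ccccc1)C1=CC=C(C(=O)OC)C(=O)O1 | intermediate
17 | bridged lactone cycloadduct (C5–O–C(=O)–C8 bridge across ring B, C6=C7; shown with the bridge on the α-face, the bridge epimer gives the same diene) | C[C@]12CCC[C@](C)(C(=O)OCc4ccccc4)[C@@]13OC(=O)[C@](C(=O)OC)(C=C3)[C@@H]2CCCl | intermediate
18 | 19-benzyl 17-methyl 12-chloro-13,14,15,16-tetranorlabda-5,7-diene-17,19-dioate (4β-CO2Bn, 4α-Me, 10β-Me, 9α-H) | C[C@]12CCC[C@](C)(C(=O)OCc3ccccc3)C1=CC=C(C(=O)OC)[C@@H]2CCCl | intermediate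
19 | 12-chloro-17-methoxy-17-oxo-13,14,15,16-tetranorlabdan-19-oic acid, 8β-ester (5α-H, 8α-H, 9α-H) | C[C@]12CCC[C@](C)(C(=O)O)[C@@H]1CC[C@H](C(=O)OC)[C@@H]2CCCl | intermediate
20 | 12-chloro-17-methoxy-17-oxo-13,14,15,16-tetranorlabdan-19-oic acid, 8α-ester (5α-H, 8β-H, 9α-H) | C[C@]12CCC[C@](C)(C(=O)O)[C@@H]1CC[C@@H](C(=O)OC)[C@@H]2CCCl | intermediate
21 | 17-methoxy-12-[(2-nitrophenyl)selanyl]-17-oxo-13,14,15,16-tetranorlabdan-19-oic acid | C[C@]12CCC[C@](C)(C(=O)O)[C@@H]1CC[C@@H](C(=O)OC)[C@@H]2CC[Se]c1ccccc1[N+](=O)[O-] | intermediate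
22 | 17-methoxy-12-[(2-nitrophenyl)seleninyl]-17-oxo-13,14,15,16-tetranorlabdan-19-oic acid | C[C@]12CCC[C@](C)(C(=O)O)[C@@H]1CC[C@@H](C(=O)OC)[C@@H]2CC[Se](=O)c1ccccc1[N+](=O)[O-] | intermediate
23 | 17-methoxy-17-oxo-13,14,15,16-tetranorlabd-11-en-19-oic acid (5α-H, 8β-H, 9α-H) | C[C@]12CCC[C@](C)(C(=O)O)[C@@H]1CC[C@@H](C(=O)OC)[C@@H]2C=C | intermediate
24 | 17-hydroxy-13,14,15,16-tetranorlabd-11-en-19-oic acid (5α-H, 8β-H, 9α-H) | C[C@]12CCC[C@](C)(C(=O)O)[C@@H]1CC[C@@H](CO)[C@@H]2C=C | intermediate
25 | 3-bromofuran-2(5H)-one | BrC1=CCOC1=O | starting material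
26 | C12 B-alkyl-9-BBN adduct of 24 with O17 and the C19 carboxyl as 9-BBN borinates | C[C@]12CCC[C@](C)(C(=O)OB3C4CCCC3CCC4)[C@@H]1CC[C@@H](COB5C6CCCC5CCC6)[C@@H]2CCB7C8CCCC7CCC8 | intermediate
27 | (4S,5R,8R,9S,10R)-17-hydroxylabd-13-en-16,15-olid-19-oic acid = (1S,4aR,5S,6R,8aR)-6-(hydroxymethyl)-1,4a-dimethyl-5-[2-(2-oxo-2,5-dihydrofuran-3-yl)ethyl]decahydronaphthalene-1-carboxylic acid | C[C@]12CCC[C@](C)(C(=O)O)[C@@H]1CC[C@@H](CO)[C@@H]2CCC1=CCOC1=O | target

**Step count**

Total steps: 13. Longest linear sequence: 13 (steps 1–13 from compound 1; compounds 2, 8, 10, 14 and 25 are bought).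

**Steps most likely to fail**

1. Step 8. The C4 centre may discriminate poorly, or in the wrong sense, between the two faces of the alkene, because the polar preference for ester-anti works against the steric preference. The reaction may also be slow, since it joins two fully substituted carbons next to a quaternary one.
Fallback: it sets out from bromide 7 and returns at 19. C4 is carried as an epimerizable methine and is methylated only after ring formation, where the C10 methyl group controls it. The absolute configuration comes from a chiral benzylic ester that the hydrogenation of step 9 removes anyway. (S)-1-Phenylethanol is transesterified with tert-butyl acetoacetate (PhMe, reflux) to (S)-1-phenylethyl 3-oxobutanoate F1. Its sodium enolate is alkylated with 7 to (1S)-1-phenylethyl (6E)-2-acetyl-9-chloro-6-methylnon-6-enoate F2. The dianion of F2 (2 equiv LDA) should react with 14 at its terminal carbon and close to the pyrone with a C4 methine F3. Heating F3 as in step 8 should give, with loss of CO2, the C4-H dienoate F4 as two separable diastereomers that differ in the hand of the C9/C10 pair. Deprotonation at C4 (KHMDS, THF, −78 °C) and MeI, expected to enter from the α-face anti to C20 (equatorial alkylation of a C4 ester enolate beside an axial C10 methyl group), gives the 1-phenylethyl analogue of 18, F5, after chromatographic removal of the diastereomer with the unnatural C9/C10 pair. F5 under the conditions of step 9 gives 19. Half of the material is lost with the unwanted diastereomer.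

2. Step 13. The bromobutenolide and the butenolide product may decompose or isomerize under the basic coupling conditions, and the alkylborane may undergo protodeboronation or β-hydride loss.
Fallback: it sets out from 20 and returns at 27. The butenolide is built by enolate alkylation and sulfoxide elimination instead of cross-coupling. The lithium salt of 20 is reduced with LiBH4 to 12-chloro-17-hydroxy-13,14,15,16-tetranorlabdan-19-oic acid F6. Excess TBSCl/imidazole, then brief K2CO3/MeOH to free the carboxyl group, gives the C17 silyl ether F7, which blocks ether formation between O17 and C12. NaI in acetone gives the C12 iodide F8. 3-(Phenylsulfanyl)oxolan-2-one F9 (from α-bromo-γ-butyrolactone, PhSH, Et3N) is converted into its lithium enolate (LiHMDS, THF/HMPA) and alkylated with the lithium carboxylate of F8 to the α-alkyl-α-phenylsulfanyl lactone F10. mCPBA at −20 °C gives the sulfoxide F11, and heating in PhMe at 100 °C (syn-elimination into the ring) gives the silyl-protected butenolide F12. HF·pyridine in THF then gives 27.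

3. Step 9. The trisubstituted C5=C6 bond between two quaternary carbons may resist saturation, the double bond may migrate to the tetrasubstituted C8=C9 position, or some cis ring fusion may form.
Fallback: it sets out from 18 and returns at 19. Hydrogenation at 1 atm over Pd/C is stopped once the benzyl ester and the C7=C8 bond are consumed, giving 12-chloro-17-methoxy-17-oxo-13,14,15,16-tetranorlabd-5-en-19-oic acid F13. The isolated C5=C6 bond is then reduced by hydrogen-atom-transfer hydrogenation (Mn(dpm)3 cat., PhSiH3, t-BuOOH, i-PrOH, rt), which passes through a tertiary C5 radical and is expected to give the thermodynamically preferred trans ring fusion, hence 19 (together with its C8 epimer 20, which step 10 converges).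

**Further compounds**

F1 | step 8 | (1S)-1-phenylethyl 3-oxobutanoate | CC(=O)CC(=O)O[C@@H](C)c1ccccc1
F2 | step 8 | (1S)-1-phenylethyl (6E)-2-acetyl-9-chloro-6-methylnon-6-enoate (C2 epimers) | ClCC/C=C(\C)CCCC(C(C)=O)C(=O)O[C@@H](C)c1ccccc1
F3 | step 8 | methyl 6-[(6E)-9-chloro-6-methyl-1-oxo-1-{[(1S)-1-phenylethyl]oxy}non-6-en-2-yl]-2-oxo-2H-pyran-3-carboxylate | ClCC/C=C(\C)CCCC(C(=O)O[C@@H](C)c1ccccc1)C1=CC=C(C(=O)OC)C(=O)O1
F4 | step 8 | 19-[(1S)-1-phenylethyl] 17-methyl 12-chloro-13,14,15,16,18-pentanorlabda-5,7-diene-17,19-dioate (natural C9/C10 pair, C4-H epimerizable) | C[C@]12CCCC(C(=O)O[C@@H](C)c3ccccc3)C1=CC=C(C(=O)OC)[C@@H]2CCCl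
F5 | step 8 | 19-[(1S)-1-phenylethyl] 17-methyl 12-chloro-13,14,15,16-tetranorlabda-5,7-diene-17,19-dioate (4β-ester, 4α-Me) | C[C@]12CCC[C@](C)(C(=O)O[C@@H](C)c3ccccc3)C1=CC=C(C(=O)OC)[C@@H]2CCCl
F6 | step 13 | 12-chloro-17-hydroxy-13,14,15,16-tetranorlabdan-19-oic acid | C[C@]12CCC[C@](C)(C(=O)O)[C@@H]1CC[C@@H](CO)[C@@H]2CCCl
F7 | step 13 | 17-{[tert-butyl(dimethyl)silyl]oxy}-12-chloro-13,14,15,16-tetranorlabdan-19-oic acid | C[C@]12CCC[C@](C)(C(=O)O)[C@@H]1CC[C@@H](CO[Si](C)(C)C(C)(C)C)[C@@H]2CCCl
F8 | step 13 | 17-{[tert-butyl(dimethyl)silyl]oxy}-12-iodo-13,14,15,16-tetranorlabdan-19-oic acid | C[C@]12CCC[C@](C)(C(=O)O)[C@@H]1CC[C@@H](CO[Si](C)(C)C(C)(C)C)[C@@H]2CCI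
F9 | step 13 | 3-(phenylsulfanyl)oxolan-2-one | O=C1OCCC1Sc1ccccc1
F10 | step 13 | 17-{[tert-butyl(dimethyl)silyl]oxy}-13-(phenylsulfanyl)labdan-16,15-olid-19-oic acid (C13 epimers) | C[C@]12CCC[C@](C)(C(=O)O)[C@@H]1CC[C@@H](CO[Si](C)(C)C(C)(C)C)[C@@H]2CCC1(Sc2ccccc2)CCOC1=O
F11 | step 13 | 17-{[tert-butyl(dimethyl)silyl]oxy}-13-(phenylsulfinyl)labdan-16,15-olid-19-oic acid | C[C@]12CCC[C@](C)(C(=O)O)[C@@H]1CC[C@@H](CO[Si](C)(C)C(C)(C)C)[C@@H]2CCC1(S(=O)c2ccccc2)CCOC1=O
F12 | step 13 | 17-{[tert-butyl(dimethyl)silyl]oxy}labd-13-en-16,15-olid-19-oic acid | C[C@]12CCC[C@](C)(C(=O)O)[C@@H]1CC[C@@H](CO[Si](C)(C)C(C)(C)C)[C@@H]2CCC1=CCOC1=O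
F13 | step 9 | 12-chloro-17-methoxy-17-oxo-13,14,15,16-tetranorlabd-5-en-19-oic acid (8β-ester shown) | C[C@]12CCC[C@](C)(C(=O)O)C1=CC[C@H](C(=O)OC)[C@@H]2CCCl
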